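In the early minutes of the summer flask, the one run I had, L came quickly and then crept, so before ranking flasks that differ in their charge of G, I read that run as a small table of gains.

in all of them: Z 0.80 M
- summer: G 0.34 M; run made earlier
- zeta: G 0.400 M; time 12 min
- epsilon: G 1.20 M; time 12 min
- theta: G 0.300 M; time 12 min
- delta: G 0.600 M; time 12 min
- alpha: G 2.50 M; time 12 min
- beta: G 0.800 M; time 12 min

summer run (percent of the Z charged)

| time / min | L / % |
|---|---|
| 1.00 | 4.4 |
| 2.00 | 6.4 |
| 3.00 | 7.3 |
| 4.00 | 8.6 |
| 5.00 | 9.8 |
| 6.00 | 10.9 |

(scatter of a reading: 0.5 percentage points)



* all flasks from highest to lowest amount of L, in percent of the Z charged, at 12 min (zeta / epsilon / theta / delta / alpha / beta)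
* the amount of L, in percent of the Z charged of the flask you put first, at 12 min
* the amount of L, in percent of the Z charged of the flask you put last, at 12 min

The first row gave 4.4 % of the Z charged in one minute, while the last row added 1.1 percentage points in its minute, so the gain had fallen to 0.250 of the first. That last row meant 0.0872 M of L, and with Z and G each reckoned as charge less L, their product still stood at 0.662 of its starting value. The gain had dropped further than the product, so I guessed that a way back was already opposing the forward step, a guess this run could not prove.

I therefore chose to treat the last row as a stop, as an assumption and although it was still gaining, and formed the stall quotient K_s, the L present divided by the product of Z and G so reckoned, an apparent equilibrium constant: 0.484 M⁻¹. It is a reading with scatter, and the remaining creep was a risk I accepted. Solving the same quotient for each charge, my own reckoning put L rising with G, with alpha at 0.403 M, or 50.4 %, and theta at 9.71 %.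

The forecast saw a burst and then “a slow steady reaction”, and it gave alpha > epsilon > beta > delta > zeta > theta, with 74 % and 15.5 %; its order matched mine, its two amounts did not.

The flasks gave alpha > epsilon > beta > delta > zeta > theta, with 48.8 % and 9.81 %.

    G ⇌ E (K = 0.379, k = 0.00138 s⁻¹)
    Z + G ⇌ L (K = 0.726 M⁻¹, k = 0.00243 M⁻¹ s⁻¹)
    Z + G ⇌ Q (K = 7.53 M⁻¹, k = 1.23 × 10⁻⁴ M⁻¹ s⁻¹)

Counted my way, alpha's L gives a quotient of 0.451 M⁻¹ against K_s of 0.484 M⁻¹, although G in alpha stood at 59.9 % of its own charge at 12.0 min, with E at 0.551 M and Q at 7.81 % of the Z charged beside L. In a neighbouring flask, alpha's charge of G with Z raised to 2.0 M, K_s gave L at 44.0 % of the Z charged, and that flask held 42.2 % of L at 12.0 min.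

The earlier runs and the new flask were generated by integration from invented constants, and the scatter is random.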